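# Total synthesis of Alternarin A from (+)-sclareolide

**Retrosynthesis**
1. The thioether comes from S-alkylation of methyl (R)-2-hydroxy-3-mercaptopropanoate on the C2′-bromomethyl enone, which is made from the C2′-CH₂OH enone.
2. The only ring still to be built, the 4-hydroxy-4-acylcyclopent-2-enone, comes from an intramolecular aldol of the Z-enedione released from an Achmatowicz pyranone. Oxidising the resulting 1,2-diol gives the C12 ketone.
3. The pyranone comes from a furyl carbinol, which is the 5-lithiofuran of a silyl-protected 2-methyl-3-(hydroxymethyl)furan added to the decalin aldehyde.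
4. The decalin aldehyde comes from (+)-sclareolide by C3β-hydroxylation, lactone opening, dehydration to the 8(17)-ene and DIBAL reduction. Rings A and B are pre-formed, with C5, C9 and C10 set.

**Assumptions**
- Enzymatic C3β-hydroxylation of sclareolide (P450 BM3 variant, or Mucor plumbeus whole cells) is available.
- The furyl-carbinol addition and the aldol give C12 and C4′ epimeric mixtures. The natural C4′ epimer is separated by HPLC after the C12 oxidation, when C12 becomes a ketone.
- Labdane-type numbering is used. C12 is the ketone carbon and C4′ is the carbinol carbon of the cyclopentenone. C2′ carries the CH₂S group.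

## Route

**Step 1**
Reactants: 1 (+)-sclareolide
Product: 2 3β-hydroxysclareolide
Conditions: P450 BM3 variant, NADPH/GDH/glucose, O₂, KPi pH 8, 25 °C
Reagents that add atoms: O₂ (O=O)
Why: Enzymatic C–H hydroxylation places the OH on the equatorial 3β position (3S) of ring A under catalyst control (P450 C–H oxidation).

**Step 2**
Reactants: 2 3β-hydroxysclareolide
Product: 3 3β-O-TBS-sclareolide
Conditions: TBSOTf, 2,6-lutidine, CH₂Cl₂, 0 °C
Reagents that add atoms: TBSOTf, C[Si](C)(C(C)(C)C)OS(=O)(=O)C(F)(F)F
Why: The silyl triflate silylates the hindered C3 alcohol, which protects it from the DIBAL, organolithium and Dess–Martin steps that follow. No stereocentre is touched.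

**Step 3**
Reactants: 3 3β-O-TBS-sclareolide
Product: 4 methyl 3β-TBSO-8α-hydroxy-13,14,15,16-tetranorlabdan-12-oate
Conditions: (i) KOH, MeOH/H₂O, 80 °C, then concentrate to the potassium carboxylate; (ii) MeI, DMF, 23 °C
Reagents that add atoms: water, O (hydrolysis of the lactone, adds H₂O); MeI, CI (adds CH₃)
Why: Hydroxide cleaves the acyl–O bond of the tertiary lactone and leaves C8 untouched. O-Methylation of the isolated carboxylate with MeI (SN2) gives the hydroxy ester without acid, which would relactonise or eliminate. Net change: 3 + H₂O + CH₂ = 4.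

**Step 4**
Reactants: 4 hydroxy ester
Product: 5 methyl 3β-TBSO-13,14,15,16-tetranorlabd-8(17)-en-12-oate
Conditions: Burgess reagent, benzene, 50 °C; then AgNO₃–silica chromatography
Reagents that add atoms: none
Why: Burgess syn-elimination (Ei) of the tertiary alcohol takes a hydrogen from the freely rotating C17 methyl, which favours the exocyclic alkene. No cation forms, so C9 is not epimerised. AgNO₃–silica removes the endocyclic isomers.

**Step 5**
Reactants: 5 methyl ester
Product: 6 3β-TBSO-13,14,15,16-tetranorlabd-8(17)-en-12-al
Conditions: DIBAL-H (1.05 equiv), CH₂Cl₂, –78 °C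
Reagents that add atoms: none
Why: Partial DIBAL reduction stops at the aldehyde at –78 °C because the tetrahedral hemiacetal aluminate is stable, and it leaves the alkene and the silyl ether untouched.

**Step 6**
Reactants: 7 methyl 2-methylfuran-3-carboxylate
Product: 8 (2-methylfuran-3-yl)methanol
Conditions: LiAlH₄, THF, 0 °C
Reagents that add atoms: none
Why: Hydride reduction converts the ester to the primary alcohol.

**Step 7**
Reactants: 8 (2-methylfuran-3-yl)methanol
Product: 9 tert-butyldimethyl[(2-methylfuran-3-yl)methoxy]silane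
Conditions: TBSCl, imidazole, DMF, 23 °C
Reagents that add atoms: TBSCl, C[Si](C)(Cl)C(C)(C)C
Why: Silylation masks the OH so that the furan can be lithiated.

**Step 8**
Reactants: 6 aldehyde; 9 silyl furan
Product: 10 furyl carbinol (C12 epimeric mixture)
Conditions: 9, n-BuLi, THF, –20 °C; then CeCl₃, –78 °C; then 6, –78 → 0 °C
Reagents that add atoms: none
Why: n-BuLi lithiates the free α-position (C5–H) of the furan. Transmetallation to cerium suppresses enolisation of the aldehyde, so 1,2-addition (organocerium carbonyl addition) gives the secondary carbinol. The new C12 stereocentre is unselective and is removed in step 11.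

**Step 9**
Reactants: 10 furyl carbinol
Product: 11 Achmatowicz pyranone (6-hydroxy-6-methyl-2H-pyran-3(6H)-one, mixture of anomers and C12 epimers)
Conditions: NBS (1.0 equiv), NaHCO₃, THF/H₂O 4:1, 0 °C
Reagents that add atoms: water, O
Why: Achmatowicz oxidative ring expansion works because the electron-rich furan reacts with NBS far faster than the 1,1-disubstituted exocyclic alkene. Water traps the bromo-oxocarbenium ion and the ring opens to the pyranone hemiketal.

**Step 10**
Reactants: 11 pyranone
Product: 12 4-hydroxy-4-(1-hydroxyalkyl)-2-(TBSOCH₂)cyclopent-2-enone (C4′ epimers)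
Conditions: DBU (0.2 equiv), THF, 0 °C
Reagents that add atoms: none
Why: Base opens the pyranone hemiketal to the Z-enedione CH₃CO–C(CH₂OTBS)=CH–CO–CH(OH)R. The methyl-ketone enolate then closes onto the other ketone in an intramolecular aldol (5-enolendo-exo-trig). This ring closure is possible because the cis alkene holds the two termini together and the aldol is reversible. The resulting 4-hydroxycyclopentenone cannot dehydrate (it would give a cyclopentadienone), so the tertiary C4′ carbinol is isolated as an epimer mixture.

**Step 11**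
Reactants: 12 diol
Product: 13 α-ketol (C12 ketone; C4′ epimers separated by HPLC)
Conditions: Dess–Martin periodinane, NaHCO₃, CH₂Cl₂, 0 °C; then preparative HPLC
Reagents that add atoms: none
Why: DMP oxidises the secondary C12 alcohol to the α-hydroxy ketone and leaves the tertiary alcohol, the alkenes and the TBS ethers untouched. This removes the C12 stereocentre, so only the C4′ epimers remain. They are diastereomers and are separated by HPLC to give the natural C4′ (R) epimer.

**Step 12**
Reactants: 13 bis-TBS α-ketol
Product: 14 triol enone (3β-OH, tertiary C4′-OH, C2′-CH₂OH)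
Conditions: HF·pyridine, pyridine/THF, 0 → 23 °C
Reagents that add atoms: none
Why: Buffered fluoride removes both TBS ethers (Si–F driven) and leaves the enone, the α-ketol and the exocyclic alkene intact.

**Step 13**
Reactants: 14 triol enone
Product: 15 allylic bromide (C2′-CH₂Br)
Conditions: CBr₄, PPh₃, CH₂Cl₂, 0 °C
Reagents that add atoms: CBr₄, BrC(Br)(Br)Br
Why: Appel bromination (SN2 on the alkoxyphosphonium) is selective for the unhindered primary allylic alcohol over the hindered C3 secondary alcohol and the tertiary alcohol.

**Step 14**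
Reactants: 16 methyl (S)-glycidate
Product: 17 methyl (R)-3-(acetylthio)-2-hydroxypropanoate
Conditions: AcSH, CH₂Cl₂, 0 → 23 °C
Reagents that add atoms: thioacetic acid, CC(=O)S
Why: Epoxide opening (SN2) by thioacetic acid occurs at the unhindered C3 and leaves C2 untouched, so the glycerate centre is retained. The descriptor changes from S to R only because CH₂S outranks CO₂Me in the CIP priorities.

**Step 15**
Reactants: 17 thioacetate
Product: 18 methyl (R)-2-hydroxy-3-mercaptopropanoate
Conditions: AcCl (cat.), MeOH, 50 °C, degassed
Reagents that add atoms: none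
Why: Acid-catalysed methanolysis (transesterification) of the thioacetate gives the free thiol without base, so there is no S→O acyl migration or racemisation of the α-hydroxy ester.

**Step 16**
Reactants: 15 allylic bromide; 18 thiol
Product: 19 Alternarin A
Conditions: Et₃N, CH₂Cl₂, 0 °C
Reagents that add atoms: none (the thiol 18 is a reactant)
Why: Thiolate S-alkylation (SN2) forms the allylic sulfide. Any SN2′ adduct (thiol at C3′ with an exocyclic methylene) is reversible by retro-Michael and re-addition, and it funnels to the conjugated endocyclic enone. The quaternary C4′ next to C3′ disfavours the C3′ product. No stereocentre is touched.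

## Compound list

1 | (+)-sclareolide | O=C1C[C@@H]2[C@@]3(C)CCCC(C)(C)[C@@H]3CC[C@@]2(C)O1 | starting material
2 | 3β-hydroxysclareolide | O=C1C[C@@H]2[C@@]3(C)CC[C@H](O)C(C)(C)[C@@H]3CC[C@@]2(C)O1 | intermediate
3 | 3β-O-TBS-sclareolide | O=C1C[C@@H]2[C@@]3(C)CC[C@H](O[Si](C)(C)C(C)(C)C)C(C)(C)[C@@H]3CC[C@@]2(C)O1 | intermediate
4 | methyl 3β-TBSO-8α-hydroxy-13,14,15,16-tetranorlabdan-12-oate | COC(=O)C[C@@H]1[C@@]2(C)CC[C@H](O[Si](C)(C)C(C)(C)C)C(C)(C)[C@@H]2CC[C@@]1(C)O | intermediate
5 | methyl 3β-TBSO-13,14,15,16-tetranorlabd-8(17)-en-12-oate | C=C1CC[C@H]2C(C)(C)[C@@H](O[Si](C)(C)C(C)(C)C)CC[C@]2(C)[C@H]1CC(=O)OC | intermediate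
6 | 3β-TBSO-13,14,15,16-tetranorlabd-8(17)-en-12-al | C=C1CC[C@H]2C(C)(C)[C@@H](O[Si](C)(C)C(C)(C)C)CC[C@]2(C)[C@H]1CC=O | intermediate
7 | methyl 2-methylfuran-3-carboxylate | COC(=O)c1ccoc1C | starting material
8 | (2-methylfuran-3-yl)methanol | OCc1ccoc1C | intermediate
9 | tert-butyldimethyl[(2-methylfuran-3-yl)methoxy]silane | Cc1occc1CO[Si](C)(C)C(C)(C)C | intermediate
10 | furyl carbinol (C12 epimeric mixture; C12 undefined) | C=C1CC[C@H]2C(C)(C)[C@@H](O[Si](C)(C)C(C)(C)C)CC[C@]2(C)[C@H]1CC(O)c1cc(CO[Si](C)(C)C(C)(C)C)c(C)o1 | intermediate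
11 | Achmatowicz pyranone (anomer and C12 mixture) | C=C1CC[C@H]2C(C)(C)[C@@H](O[Si](C)(C)C(C)(C)C)CC[C@]2(C)[C@H]1CC1OC(C)(O)C(CO[Si](C)(C)C(C)(C)C)=CC1=O | intermediate
12 | cyclopentenone 1,2-diol (C12 undefined; C4′ drawn as natural R epimer, formed with its epimer) | C=C1CC[C@H]2C(C)(C)[C@@H](O[Si](C)(C)C(C)(C)C)CC[C@]2(C)[C@H]1CC(O)[C@]1(O)C=C(CO[Si](C)(C)C(C)(C)C)C(=O)C1 | intermediate
13 | α-ketol bis-TBS ether (C4′ R) | C=C1CC[C@H]2C(C)(C)[C@@H](O[Si](C)(C)C(C)(C)C)CC[C@]2(C)[C@H]1CC(=O)[C@]1(O)C=C(CO[Si](C)(C)C(C)(C)C)C(=O)C1 | intermediate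
14 | triol enone | C=C1CC[C@H]2C(C)(C)[C@@H](O)CC[C@]2(C)[C@H]1CC(=O)[C@]1(O)C=C(CO)C(=O)C1 | intermediate
15 | allylic bromide | C=C1CC[C@H]2C(C)(C)[C@@H](O)CC[C@]2(C)[C@H]1CC(=O)[C@]1(O)C=C(CBr)C(=O)C1 | intermediate
16 | methyl (S)-glycidate | COC(=O)[C@@H]1CO1 | starting material
17 | methyl (R)-3-(acetylthio)-2-hydroxypropanoate | CC(=O)SC[C@H](O)C(=O)OC | intermediate
18 | methyl (R)-2-hydroxy-3-mercaptopropanoate | SC[C@H](O)C(=O)OC | intermediate
19 | Alternarin A | C=C1CC[C@H]2C(C)(C)[C@@H](O)CC[C@]2(C)[C@H]1CC(=O)[C@]1(O)C=C(CSC[C@H](O)C(=O)OC)C(=O)C1 | target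

**Total steps:** 16. **Longest linear sequence:** 12 steps from sclareolide (steps 1–5, 8–13, 16).

## Three steps most likely to fail

1. **Step 4, exocyclic dehydration.** Burgess elimination may give the Δ7 or Δ8(9) isomers.
   - Fallback: form the tertiary methyl xanthate (NaH, CS₂, MeI) and do a Chugaev pyrolysis. This is a different syn-elimination that favours the accessible C17 hydrogens.
2. **Step 10 (with step 8), C4′ stereocontrol.** The aldol is not catalyst-controlled and the C12 epimers lead to C4′ epimers, so the yield of the natural epimer is capped.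
   - Fallback: make the furyl ketone from the Weinreb amide of 5 plus the furyllithium, reduce it with a CBS catalyst to a single C12 epimer, and let 1,2-induction in the aldol set C4′.
3. **Step 9, Achmatowicz oxidation.** NBS may brominate the exocyclic alkene or over-oxidise.
   - Fallback: use singlet-oxygen furan photooxidation (rose bengal, O₂, hν, MeOH; then Me₂S) to give the Z-enedione directly, which goes on to the step 10 aldol. This route is chemoselective for the furan over the alkene.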